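The grey flask holds a small charge: 0.200 M of substrate and 0.240 M of partner, the amber run's charge cut to a quarter, with the same 0.0800 M of free catalyst.

all flasks: free catalyst 0.0800 M
- amber: substrate 0.800 M; partner 0.960 M
- ochre: substrate 0.400 M; partner 0.560 M
- violet: substrate 0.800 M; partner 2.90 M
- green: substrate 1.60 M; partner 0.960 M
- grey: substrate 0.200 M; partner 0.240 M; time 32 min

- amber run (time / min: [product] / M): 4.0: 0.028; 8.0: 0.086; 12: 0.106; 16: 0.152; 20: 0.198; 24: 0.245; 28: 0.274; 32: 0.330
- ochre run (time / min: [product] / M): 4.0: 0.019; 8.0: 0.062; 12: 0.088; 16: 0.121; 20: 0.141; 24: 0.154; 28: 0.164; 32: 0.224
- violet run (time / min: [product] / M): 4.0: 0; 8.0: 0.015; 12: 0.030; 16: 0.027; 20: 0.033; 24: 0.013; 28: 0.032; 32: 0.050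
- green run (time / min: [product] / M): 4.0: 0.073; 8.0: 0.172; 12: 0.272; 16: 0.352; 20: 0.437; 24: 0.513; 28: 0.596; 32: 0.659

(each reading ± 0.01 M)

- Overall: substrate + partner -> product, with free catalyst as catalyst.
- Constant volume, constant temperature.
- Readings of a species count what is bound in complexes too.
- An order is taken over about fifteen percent of the charge, up and down.

1. the power of [partner] that the first rate follows, about the charge of the amber run; measure it at two percent of substrate made into product
2. the power of [substrate] that the first rate follows, about the charge of the amber run; measure it at two percent of substrate made into product (one fixed amount of product, the same in the runs compared)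
3. the ochre run starts with 0.400 M less of substrate and of partner than the amber run, and with no product. Compared where both hold the same amount of substrate, once fifteen percent of what the ochre run was charged with has turned into product, is the ochre run faster, slower or alike (within a tenth)?
4. product in the grey run at 32 min, as a share of the substrate charged

I compare the grey run with the amber run, which has the same ratio of substrate to partner, and I take as zero of my scale a pseudo-first-order flask, in which the share of substrate turned at a given time does not depend on the charge. On that zero, the grey run stands level with the amber run's 41.2% at 32 min.

The departure from that zero can be measured. By 20 min the amber run has turned 24.8% of its substrate, and this gives 70.3 min for the time divided by minus the logarithm of the share unturned. I call this τ the clearing time; on my zero it stays the same from charge to charge.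

The readings at that same time give, for the other runs:

τ(ochre) = 46.0 min

τ(green) = 62.7 min

The green run has twice the substrate of the amber run at the same c(partner), and its τ is 62.7 min against 70.3 min. The ochre run has less substrate and less partner than the amber run, and its τ is shorter than the amber run's. So I lay the change on c(partner), with a straight line through the ochre and amber runs:

τ(grey) = 26.6 min

share at 32 min = 70.0%

In my estimate the grey run ends at a higher share than the amber run's 41.2%, with a clearing time shorter than the amber run's, although their charges stand in one ratio. This is an estimate: the grey run's 0.240 M of partner is less than the ochre run's 0.560 M, the lower end of the line, and at 2.90 M of partner the violet run's reading of 496 min stands above the line, so the line does not hold up there.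

The forecast gives −1.2, 0.95, alike and 60% for the questions in turn, holding that “Partner inhibits”, and its share is lower than my 70.0%.

The order in c(partner) comes to −1.1, the order in c(substrate) to 1.3, the ochre run against the amber run is alike, and the grey run comes to 67.7% at 32 min.

    free catalyst + substrate → loaded catalyst + by-product (1.092 M⁻¹ min⁻¹)
    loaded catalyst + partner → product + free catalyst (3.078 M⁻¹ min⁻¹)
    free catalyst + partner ⇌ idle catalyst-reagent complex, settled at all times (2.670 M⁻¹)
    substrate + partner ⇌ idle substrate-reagent adduct, settled at all times (3.320 M⁻¹)

The amber run needs 19.4 min to reach a quarter of its substrate, a clearing time of 67.4 min. The grey run's own clearing time is 28.3 min, a little longer than my 26.6 min. Against the amber reading of 70.3 min, the green run clears in 61.8 min at a quarter of its substrate and in 62.8 min at half.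

Readings and results stem from a simulated flask on assumed constants, noise included.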